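**Retrosynthetic overview**

1. The 4-hydroxybenzoyl carbon is attached last, at C6, the only ring C–H then left. This is done by directed lithiation, addition to 4-(methoxymethoxy)benzaldehyde, oxidation and loss of three MOM groups (chromene numbering O1, C2, C3, C4, C4a, C5–C8, C8a throughout).
2. The 8-prenyl-2H-chromene core is made in one operation from a chloroarene: an aryne across C8–C8a, closure of the pyran ring (ring B) through the O1–C8a bond, and formation of the C8–prenyl bond from the aryl anion that the closure leaves behind.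
3. Enabling feature: in ring A, C8a (which must carry O1) lies between C4a, which carries the cis C4=C3–C2(Me)2–O1 arm, and C8, which carries the prenyl group and is flanked by the C7 oxygen. C4a, C8a and C8 thus become tether anchor, attacked aryne carbon and metalated aryne carbon, and the C7 oxygen both acidifies H8 and steers the nucleophile to C8a.
4. The aryne precursor comes from 5-chlororesorcinol by bis-MOM protection, iodination next to chlorine, Sonogashira coupling with 2-methylbut-3-yn-2-ol and cis semi-hydrogenation.
5. Ring order: ring A is bought, ring B is the only ring formed (in the key step), and the 4-hydroxyphenyl ring arrives with the aldehyde.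

Key step: step 5

Remark: 5-chlorobenzene-1,3-diol, 2-methylbut-3-yn-2-ol, 1-bromo-3-methylbut-2-ene and 4-(methoxymethoxy)benzaldehyde are taken as commercial; the target has no stereocentre, and its only stereo-element is the cis C3=C4 bond held in ring B.

**Route**

Step 1
Reactants: 1 5-chlorobenzene-1,3-diol
Product: 2 1-chloro-3,5-bis(methoxymethoxy)benzene
Conditions: MOMCl (2.6 equiv), i-Pr2NEt (3 equiv), CH2Cl2, 0 °C to rt
Reagents that add atoms: chloromethyl methyl ether (MOMCl), COCCl
Why: O-alkylation of both phenols (MOM protection) is routine and gives acetals that survive lithium amides and organolithiums and later direct the ortho-metalation.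

Step 2
Reactants: 2 1-chloro-3,5-bis(methoxymethoxy)benzene
Product: 3 1-chloro-2-iodo-3,5-bis(methoxymethoxy)benzene
Conditions: NIS (1.05 equiv), MeCN, 0 °C to rt, dark
Reagents that add atoms: N-iodosuccinimide (NIS), O=C1CCC(=O)N1I
Why: Electrophilic aromatic iodination should go to the position next to chlorine, which is para to one OMOM group and ortho to the other, as halogenation of 5-substituted resorcinol diethers generally does, because the position between the two OMOM groups has only ortho activation and is the more crowded one.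

Step 3
Reactants: 3 1-chloro-2-iodo-3,5-bis(methoxymethoxy)benzene; 4 2-methylbut-3-yn-2-ol
Product: 5 4-[2-chloro-4,6-bis(methoxymethoxy)phenyl]-2-methylbut-3-yn-2-ol
Conditions: PdCl2(PPh3)2 (3 mol %), CuI (6 mol %), Et3N, THF, 55 °C
Reagents that add atoms: none
Why: Sonogashira coupling should occur only at the C–I bond, since oxidative addition into the electron-rich C–Cl bond is far slower under these conditions.

Step 4
Reactants: 5 4-[2-chloro-4,6-bis(methoxymethoxy)phenyl]-2-methylbut-3-yn-2-ol
Product: 6 (3Z)-4-[2-chloro-4,6-bis(methoxymethoxy)phenyl]-2-methylbut-3-en-2-ol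
Conditions: H2 (1 atm), Pd/CaCO3 poisoned with Pb(OAc)2 (Lindlar catalyst), quinoline, EtOAc, rt, stopped after one equivalent of H2
Reagents that add atoms: none
Why: Lindlar semi-hydrogenation delivers both hydrogens to one face of the alkyne on the poisoned surface, so the Z-alkene (a geometry, not a stereocentre) should form, with the aryl chloride and the MOM ethers untouched.

Step 5
Reactants: 6 (3Z)-4-[2-chloro-4,6-bis(methoxymethoxy)phenyl]-2-methylbut-3-en-2-ol; 7 1-bromo-3-methylbut-2-ene (prenyl bromide)
Product: 10 5,7-bis(methoxymethoxy)-2,2-dimethyl-8-(3-methylbut-2-en-1-yl)-2H-chromene, via aryne alkoxide 8 (not isolated), via 8-lithiochromene 9 (not isolated)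
Conditions: LiTMP (2.2 equiv), THF (0.03 M), −78 to −10 °C; then CuBr·SMe2 (10 mol %), 7 (3 equiv), −78 °C to rt
Reagents that add atoms: none
Why: Proposed new method: the first equivalent of LiTMP gives the lithium alkoxide of 6 and the second removes H8, the ring hydrogen acidified by both the chlorine and the C7 OMOM group, so that loss of LiCl gives aryne 8 (C8≡C8a), whose cis-held alkoxide O1 adds to C8a to give aryllithium 9 with the carbanion on C8, which copper-catalysed allylic substitution with 7 at its primary carbon should convert to 10. The closest known reactions are the base-induced benzyne cyclization of haloarenes carrying a tethered alkoxide (chromans, dihydrobenzofurans) and the one-pot aryne formation, nucleophile addition and electrophile trapping run with LiTMP; new is the use of the aryl anion left by an alkoxide closure for a C-allylation in the same flask. Ring B closes by in-plane attack of O1 on the aryne carbon C8a, formally 6-exo-dig, which is the only closure the three-atom cis arm can reach. No stereocentre is formed, and the cis C3=C4 geometry set in step 4 is simply locked into the ring. The step needs H8 rather than H6 to be removed (lithiation at C6 is reversible through the liberated amine and unproductive, while lithiation at C8 is drained by loss of LiCl), O1 rather than amide or aryllithium to capture the aryne (hindered amide, high dilution, six-membered intramolecular delivery, and the C7 oxygen polarises the aryne toward attack at C8a), and survival of 9 until allylation (a carbanion flanked by two oxygens is less basic than LiTMP, so the free amine should not quench it).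

Step 6
Reactants: 10 5,7-bis(methoxymethoxy)-2,2-dimethyl-8-(3-methylbut-2-en-1-yl)-2H-chromene; 11 4-(methoxymethoxy)benzaldehyde
Product: 13 [5,7-bis(methoxymethoxy)-2,2-dimethyl-8-(3-methylbut-2-en-1-yl)-2H-chromen-6-yl][4-(methoxymethoxy)phenyl]methanol (racemic), via 6-lithiochromene 12 (not isolated)
Conditions: n-BuLi (1.2 equiv), THF, −78 to 0 °C; then 11 (1.3 equiv), −78 °C to rt; H2O
Reagents that add atoms: none
Why: Directed ortho-metalation should take place at C6, the only aromatic hydrogen left and one flanked by two chelating OMOM groups, and 1,2-addition of the aryllithium to the aldehyde gives the carbinol as a racemate whose stereocentre is erased in the next step.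

Step 7
Reactants: 13 [5,7-bis(methoxymethoxy)-2,2-dimethyl-8-(3-methylbut-2-en-1-yl)-2H-chromen-6-yl][4-(methoxymethoxy)phenyl]methanol
Product: 14 [5,7-bis(methoxymethoxy)-2,2-dimethyl-8-(3-methylbut-2-en-1-yl)-2H-chromen-6-yl][4-(methoxymethoxy)phenyl]methanone
Conditions: Dess–Martin periodinane (1.3 equiv), CH2Cl2, 0 °C to rt
Reagents that add atoms: none
Why: Dess–Martin oxidation of the doubly benzylic secondary alcohol runs under nearly neutral conditions that should leave the MOM acetals, the prenyl olefin and the chromene olefin intact.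

Step 8
Reactants: 14 [5,7-bis(methoxymethoxy)-2,2-dimethyl-8-(3-methylbut-2-en-1-yl)-2H-chromen-6-yl][4-(methoxymethoxy)phenyl]methanone
Product: 15 [5,7-dihydroxy-2,2-dimethyl-8-(3-methylbut-2-en-1-yl)-2H-chromen-6-yl](4-hydroxyphenyl)methanone (vismiaphenone E)
Conditions: HCl (3 M aq), MeOH, 40 °C
Reagents that add atoms: none
Why: Acid-catalysed acetal exchange with methanol (MOM cleavage) should free all three phenols, the two MOM groups ortho to the ketone going fastest through hydrogen-bond assistance, under conditions mild enough for the prenyl and chromene olefins.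

**Compound list**

1 | 5-chlorobenzene-1,3-diol | Oc1cc(O)cc(Cl)c1 | starting material
2 | 1-chloro-3,5-bis(methoxymethoxy)benzene | COCOc1cc(Cl)cc(OCOC)c1 | intermediate
3 | 1-chloro-2-iodo-3,5-bis(methoxymethoxy)benzene | COCOc1cc(Cl)c(I)c(OCOC)c1 | intermediate
4 | 2-methylbut-3-yn-2-ol | CC(C)(O)C#C | starting material
5 | 4-[2-chloro-4,6-bis(methoxymethoxy)phenyl]-2-methylbut-3-yn-2-ol | COCOc1cc(Cl)c(C#CC(C)(C)O)c(OCOC)c1 | intermediate
6 | (3Z)-4-[2-chloro-4,6-bis(methoxymethoxy)phenyl]-2-methylbut-3-en-2-ol | COCOc1cc(Cl)c(/C=C\C(C)(C)O)c(OCOC)c1 | intermediate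
7 | 1-bromo-3-methylbut-2-ene (prenyl bromide) | CC(C)=CCBr | starting material
8 | lithium (3Z)-4-[2,3-didehydro-4,6-bis(methoxymethoxy)phenyl]-2-methylbut-3-en-2-olate (aryne, C8≡C8a) | [Li]OC(C)(C)/C=C\C1=C(OCOC)C=C(OCOC)C#C1 | intermediate (not isolated)
9 | [5,7-bis(methoxymethoxy)-2,2-dimethyl-2H-chromen-8-yl]lithium | [Li]c1c(OCOC)cc(OCOC)c2C=CC(C)(C)Oc12 | intermediate (not isolated)
10 | 5,7-bis(methoxymethoxy)-2,2-dimethyl-8-(3-methylbut-2-en-1-yl)-2H-chromene | CC(C)=CCc1c(OCOC)cc(OCOC)c2C=CC(C)(C)Oc12 | intermediate
11 | 4-(methoxymethoxy)benzaldehyde | COCOc1ccc(C=O)cc1 | starting material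
12 | [5,7-bis(methoxymethoxy)-2,2-dimethyl-8-(3-methylbut-2-en-1-yl)-2H-chromen-6-yl]lithium | CC(C)=CCc1c(OCOC)c([Li])c(OCOC)c2C=CC(C)(C)Oc12 | intermediate (not isolated)
13 | [5,7-bis(methoxymethoxy)-2,2-dimethyl-8-(3-methylbut-2-en-1-yl)-2H-chromen-6-yl][4-(methoxymethoxy)phenyl]methanol (racemic) | CC(C)=CCc1c(OCOC)c(C(O)c3ccc(OCOC)cc3)c(OCOC)c2C=CC(C)(C)Oc12 | intermediate
14 | [5,7-bis(methoxymethoxy)-2,2-dimethyl-8-(3-methylbut-2-en-1-yl)-2H-chromen-6-yl][4-(methoxymethoxy)phenyl]methanone | CC(C)=CCc1c(OCOC)c(C(=O)c3ccc(OCOC)cc3)c(OCOC)c2C=CC(C)(C)Oc12 | intermediate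
15 | [5,7-dihydroxy-2,2-dimethyl-8-(3-methylbut-2-en-1-yl)-2H-chromen-6-yl](4-hydroxyphenyl)methanone (vismiaphenone E) | CC(C)=CCc1c(O)c(C(=O)c2ccc(O)cc2)c(O)c2c1OC(C)(C)C=C2 | target

**Step count and risks**

Total step count: 8. Longest linear sequence: 8 steps (1 to 15).

Steps most likely to fail:

Step 5. Three processes could defeat it: capture of the aryne by lithium amide or by aryllithium before the alkoxide closes, protonation of the C8 carbanion by the liberated amine before allylation, and allylation at the tertiary end of the prenyl unit. The fallback uses known chemistry and runs from 6 to 13. The same O1–C8a bond is closed by palladium-catalysed intramolecular C–O coupling of the aryl chloride with the tertiary alcohol (Pd(OAc)2, 2-(di-tert-butylphosphino)-1,1'-binaphthyl, Cs2CO3, toluene, 80 °C), which should give 5,7-bis(methoxymethoxy)-2,2-dimethyl-2H-chromene F1. Directed lithiation of F1 between its two OMOM groups (n-BuLi, THF, −78 to 0 °C) and addition to 11 should give [5,7-bis(methoxymethoxy)-2,2-dimethyl-2H-chromen-6-yl][4-(methoxymethoxy)phenyl]methanol F2. Treatment of F2 with n-BuLi (2.2 equiv) forms the alkoxide and then lithiates C8, by then the last ring hydrogen, and copper-catalysed reaction with 7 (CuBr·SMe2, 10 mol %) should give 13, where the route is rejoined before step 7.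

Step 8. The acid could drive cyclization of the prenyl group onto the freed C7 hydroxyl or addition of HCl or methanol to the olefins, or the para MOM group could lag and force harsher treatment. The fallback keeps the prenyl olefin out of the acid step and runs from 6 to 15. Step 5 is run with allyl bromide in place of 7 to give 5,7-bis(methoxymethoxy)-2,2-dimethyl-8-(prop-2-en-1-yl)-2H-chromene F3. Lithiation at C6 and addition to 11 as in step 6 should give [5,7-bis(methoxymethoxy)-2,2-dimethyl-8-(prop-2-en-1-yl)-2H-chromen-6-yl][4-(methoxymethoxy)phenyl]methanol F4. Dess–Martin oxidation should give [5,7-bis(methoxymethoxy)-2,2-dimethyl-8-(prop-2-en-1-yl)-2H-chromen-6-yl][4-(methoxymethoxy)phenyl]methanone F5. HCl/MeOH, to which a monosubstituted allyl group is indifferent, should give [5,7-dihydroxy-2,2-dimethyl-8-(prop-2-en-1-yl)-2H-chromen-6-yl](4-hydroxyphenyl)methanone F6. Cross-metathesis of F6 with 2-methylbut-2-ene (second-generation Grubbs catalyst, CH2Cl2, 40 °C), to which the hindered ring olefin should be inert, then turns the allyl group into the prenyl group of 15.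

Step 4. The hydrogenation could run on to the saturated alcohol, stall at the hindered alkyne, or give partial cis-to-trans isomerization on the catalyst. The fallback sets the geometry by olefination instead, runs from 1 to 6, and also bypasses steps 2 and 3. Vilsmeier–Haack formylation of 1 (POCl3, DMF, MeCN; then aqueous hydrolysis) para to one hydroxyl and next to chlorine should give 2-chloro-4,6-dihydroxybenzaldehyde F7. Protection (MOMCl, NaH, DMF) should give 2-chloro-4,6-bis(methoxymethoxy)benzaldehyde F8. Still–Gennari olefination (methyl bis(2,2,2-trifluoroethyl)phosphonoacetate, KHMDS, 18-crown-6, THF, −78 °C) should give methyl (2Z)-3-[2-chloro-4,6-bis(methoxymethoxy)phenyl]prop-2-enoate F9. Double addition of MeLi in the presence of CeCl3 (THF, −78 °C) should give 6.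

**Further compounds**

F1 | step 5 | 5,7-bis(methoxymethoxy)-2,2-dimethyl-2H-chromene | COCOc1cc(OCOC)c2C=CC(C)(C)Oc2c1
F2 | step 5 | [5,7-bis(methoxymethoxy)-2,2-dimethyl-2H-chromen-6-yl][4-(methoxymethoxy)phenyl]methanol (racemic) | COCOc1cc2OC(C)(C)C=Cc2c(OCOC)c1C(O)c3ccc(OCOC)cc3
F3 | step 8 | 5,7-bis(methoxymethoxy)-2,2-dimethyl-8-(prop-2-en-1-yl)-2H-chromene | C=CCc1c(OCOC)cc(OCOC)c2C=CC(C)(C)Oc12
F4 | step 8 | [5,7-bis(methoxymethoxy)-2,2-dimethyl-8-(prop-2-en-1-yl)-2H-chromen-6-yl][4-(methoxymethoxy)phenyl]methanol (racemic) | C=CCc1c(OCOC)c(C(O)c3ccc(OCOC)cc3)c(OCOC)c2C=CC(C)(C)Oc12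
F5 | step 8 | [5,7-bis(methoxymethoxy)-2,2-dimethyl-8-(prop-2-en-1-yl)-2H-chromen-6-yl][4-(methoxymethoxy)phenyl]methanone | C=CCc1c(OCOC)c(C(=O)c3ccc(OCOC)cc3)c(OCOC)c2C=CC(C)(C)Oc12
F6 | step 8 | [5,7-dihydroxy-2,2-dimethyl-8-(prop-2-en-1-yl)-2H-chromen-6-yl](4-hydroxyphenyl)methanone | C=CCc1c(O)c(C(=O)c3ccc(O)cc3)c(O)c2C=CC(C)(C)Oc12
F7 | step 4 | 2-chloro-4,6-dihydroxybenzaldehyde | O=Cc1c(O)cc(O)cc1Cl
F8 | step 4 | 2-chloro-4,6-bis(methoxymethoxy)benzaldehyde | COCOc1cc(Cl)c(C=O)c(OCOC)c1
F9 | step 4 | methyl (2Z)-3-[2-chloro-4,6-bis(methoxymethoxy)phenyl]prop-2-enoate | COCOc1cc(Cl)c(/C=C\C(=O)OC)c(OCOC)c1
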